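- G is what we count, as a fraction of the D charged, and at the end of a flask that fraction is a share: what the G route took of D against whatever else took it.

| flask | D | X | J | temperature | remark | time |
|---|---|---|---|---|---|---|
| east | 0.016 M | 8 mM | 0.24 mM | 5 °C | run made earlier |  |
| north-east | 0.016 M | 8 mM | 0.72 mM | 25 °C | run made earlier |  |
| west | 0.016 M | 8 mM | 2.6 mM | 5 °C | run made earlier |  |
| north | 0.035 M | 8 mM | 0.80 mM | 25 °C | run made earlier |  |
| autumn | 0.030 M | 8.00 mM | 3.0 mM | 10 °C |  | 12 d |
| dusk | 0.016 M | 12.0 mM | 1.5 mM | 25 °C |  | 12 d |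
| spring | 0.016 M | 8.00 mM | 0.80 mM | 25 °C |  | 12 d |
| winter | 0.016 M | 4.00 mM | 0.20 mM | 25 °C |  | 12 d |
| dawn | 0.050 M | 8.00 mM | 0.80 mM | 40 °C |  | 12 d |

- east (time / d: G / %, D / %): 3.00: 6.9, 65.9; 8.00: 12.2, 38.0; 15.0: 16.7, 18.8; 20.0: 18.4, 13.1
- north-east (time / d: G / %, D / %): 0.625: 16.0, 44.2; 1.67: 20.5, 14.2; 4.00: 23.5, 2.3; 8.00: 23.4, 0
- west (time / d: G / %, D / %): 1.67: 29.7, 53.9; 5.00: 55.3, 16.7; 10.0: 66.5, 2.1; 20.0: 68.5, 0
- north (time / d: G / %, D / %): 2.00: 23.9, 12.2; 4.00: 25.6, 1.5; 6.00: 27.7, 0.8; 8.00: 27.3, 2.0

(readings scatter by 1 percentage point)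

1. the flasks by amount of G, in percent of the D charged, highest first, at 12 d (autumn / dusk / spring / winter / dawn)
2. the amount of G, in percent of the D charged of the flask you put first, at 12 d
3. the amount of G, in percent of the D charged of the flask you put last, at 12 d

- Something besides J consumes D. From the east run to the west run at 5 °C, J rises by a factor of 10.8, but the first-order constant of D loss, read at 8.00 d and 5.00 d, rises by a factor of 2.96.
- So we fold the flask into one number, W, the charge of J divided by h, the charge at which G would take half of D. W is a selectivity factor, and the end fraction of G is W over one plus W, that is, J/(J+h).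
- The north-east run ends at 23.4% with J 0.72 mM, which gives 2.36 mM, the half-share charge at 25 °C. The west run ends at 68.5% with J 2.6 mM, which gives 1.20 mM at 5 °C. We interpolate ln h linearly in temperature.
- Late D readings are low, 2.1% in the west run at 10.0 d, so we read the flasks at 12 d as finished. Our own figures are autumn 67.9%, dusk 38.9%, spring 25.3%, dawn 16.9% and winter 7.82%.
- Is one number enough? The north run, with more D and the J of spring, reads 27.3% against our 25.3%, which is 2 percentage points apart with a scatter of 1 point. The east run is worse: G is 21.2% of the D used, against 16.7% from W. No run changes X, so dusk and winter hold a guess.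
- The forecast gives autumn > dusk > spring > dawn > winter, with 65% and 12%, on the ground that “G forms only by the catalysed route”.

    D + J → J + G (k = 0.340 M⁻¹ min⁻¹, Ea = 56.0 kJ mol⁻¹)
    D → Z (k = 4.20 × 10⁻⁴ min⁻¹, Ea = 91.0 kJ mol⁻¹)
    D + X → E (k = 0.0370 M⁻¹ min⁻¹, Ea = 55.0 kJ mol⁻¹)
    J → L (k = 2.00 × 10⁻⁴ min⁻¹, Ea = 112 kJ mol⁻¹)
    (constants at 25 °C)

- The flasks stand autumn > dusk > spring > dawn > winter, with autumn at 70.5% against our 67.9% and winter at 8.80% against our 7.82%. Autumn holds 0.165% of its D at 12.0 d, and its G is still 70.6% at 120 d. Spring has the temperature and the X of the north-east run, so 2.36 mM gives it W = 0.339, and at 12.0 d the fraction of G in spring stands to the fractions of Z and E together at 0.342.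

The readings were generated by integration on assumed constants, and the scatter is random.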